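**Retrosynthetic overview**

1. The target (16) is taken back to its bis-TIPS ether 15; both silyl ethers are removed with fluoride in the last step.
2. 15 is cut in one operation to the open diaryl ether amide 10 and prenal (11). The C10–C11 bond of the oxepine ring and the C11–CH and O–CMe2 bonds of the pyran ring are all made in step 7 (lateral metalation/anionic cyclisation → lithium enolate → aldol condensation → oxa-6π electrocyclisation).
3. Enabling feature: C11 of the central oxepine ring lies between ring A and C10, the carbon that carries the pyran oxygen. Closing the seven-membered ring by acylation therefore delivers the O–C10=C11 enolate, a 1,3-O,C-dinucleophile that matches the CH=CH–CMe2 unit of prenal; the gem-dimethyl carbon of the pyran drives the 1-oxatriene to close.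
4. 10 comes from an Ullmann diaryl ether coupling of phenol 9 (ring A: methyl = future C11, prenyl, OTIPS) with bromo amide 3 (ring B: amide carbon = future C10). 9 is made from 5-bromo-2,4-dihydroxybenzaldehyde (4) and 3 from 2-bromo-4-hydroxybenzoic acid (1).
5. Ring order: rings A and B are bought; the oxygen bridge is set in step 6; the oxepine ring and then the pyran ring are closed in step 7.

Key step: step 7

Remark: the target has no stereocentre (the cis C=C of the pyran is fixed by the ring), so no step needs stereocontrol. Locants follow dibenz[b,f]oxepine numbering: ring A is the prenylated ring (C1–C4, C4a, C11a) and ring B is the ring joined to C10 (C5a–C9a).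

**Route**

Step 1
Reactants: 1 2-bromo-4-hydroxybenzoic acid
Product: 2 2-bromo-N,N-diethyl-4-hydroxybenzamide
Conditions: DIC, HOBt (cat.), HNEt2 (3 equiv), DMF, 0 °C → rt
Reagents that add atoms: diethylamine, CCNCC
Why: Carbodiimide-mediated amide coupling through the HOBt active ester should activate the carboxylic acid far faster than the phenol, and any aryl ester formed is re-opened by the excess amine.

Step 2
Reactants: 2 2-bromo-N,N-diethyl-4-hydroxybenzamide
Product: 3 2-bromo-N,N-diethyl-4-[(triisopropylsilyl)oxy]benzamide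
Conditions: TIPSCl, imidazole, DMF, rt
Reagents that add atoms: chlorotriisopropylsilane (TIPSCl), CC(C)[Si](Cl)(C(C)C)C(C)C
Why: Standard phenol silylation; the bulky TIPS ether is chosen because it should withstand carbonate in hot toluene and LiN(i-Pr)2 and still be cleaved by fluoride at the end.

Step 3
Reactants: 4 5-bromo-2,4-dihydroxybenzaldehyde
Product: 5 5-bromo-2-hydroxy-4-[(triisopropylsilyl)oxy]benzaldehyde
Conditions: TIPSCl (1.05 equiv), imidazole, CH2Cl2, 0 °C
Reagents that add atoms: chlorotriisopropylsilane (TIPSCl), CC(C)[Si](Cl)(C(C)C)C(C)C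
Why: Regioselective O-silylation, because the 2-OH is tied up in a hydrogen bond to the aldehyde and the more acidic 4-OH reacts first; the 2-OH is thus kept free for the later diaryl ether.

Step 4
Reactants: 5 5-bromo-2-hydroxy-4-[(triisopropylsilyl)oxy]benzaldehyde
Product: 7 4-bromo-2-methyl-5-[(triisopropylsilyl)oxy]phenol, via benzylic alcohol 6 (not isolated)
Conditions: Et3SiH (3 equiv), TFA, CH2Cl2, 0 °C → rt
Reagents that add atoms: none
Why: Ionic hydrogenation of an electron-rich benzaldehyde: hydride reduction to 6, acid-promoted loss of the benzylic oxygen assisted by the ortho-hydroxyl and para-silyloxy groups, then a second hydride transfer, conditions to which the aryl bromide and the aryl TIPS ether should be inert.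

Step 5
Reactants: 7 4-bromo-2-methyl-5-[(triisopropylsilyl)oxy]phenol
Product: 9 2-methyl-4-(3-methylbut-2-en-1-yl)-5-[(triisopropylsilyl)oxy]phenol, via dilithio species 8 (not isolated)
Conditions: t-BuLi (3.0 equiv), THF, −78 °C; then prenyl bromide (1.2 equiv), CuBr·SMe2 (10 mol%), −78 → 0 °C; H2O
Reagents that add atoms: prenyl bromide (1-bromo-3-methylbut-2-ene), CC(C)=CCBr
Why: Bromine–lithium exchange followed by SN2 alkylation of the aryllithium at the unhindered primary end of prenyl bromide; three equivalents of t-BuLi cover the phenol proton, the exchange and the t-BuBr formed, and at −78 °C the TIPS group should stay on oxygen.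

Step 6
Reactants: 9 2-methyl-4-(3-methylbut-2-en-1-yl)-5-[(triisopropylsilyl)oxy]phenol; 3 2-bromo-N,N-diethyl-4-[(triisopropylsilyl)oxy]benzamide
Product: 10 N,N-diethyl-2-{2-methyl-4-(3-methylbut-2-en-1-yl)-5-[(triisopropylsilyl)oxy]phenoxy}-4-[(triisopropylsilyl)oxy]benzamide
Conditions: Cu(MeCN)4PF6 (10 mol%), Cs2CO3 (2 equiv), toluene, 110 °C
Reagents that add atoms: none
Why: Ullmann-type diaryl ether synthesis with monovalent copper, in which the ortho carboxamide of 3 assists the copper at the C–Br bond (the ortho-halobenzamide/phenol coupling) and the non-polar medium should keep both silyl ethers intact.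

Step 7
Reactants: 10 N,N-diethyl-2-{2-methyl-4-(3-methylbut-2-en-1-yl)-5-[(triisopropylsilyl)oxy]phenoxy}-4-[(triisopropylsilyl)oxy]benzamide; 11 3-methylbut-2-enal (prenal)
Product: 15 bis(triisopropylsilyl) ether of the target, via lithium enolate 12 (not isolated), via lithium aldolate 13 (not isolated), via (Z)-dienone 14 (not isolated)
Conditions: LiN(i-Pr)2 (2.3 equiv), THF, 0 °C → rt; then t-BuOH (3 equiv), −78 °C; then 11 (2 equiv), −78 → 45 °C; H2O
Reagents that add atoms: none
Why: Proposed new method: LiN(i-Pr)2, complexed to the diethylamide on ring B, should deprotonate the neighbouring ring-A methyl group (future C11); the benzyllithium attacks the amide carbonyl (future C10) and expels LiNEt2, the oxepinone is deprotonated at once to enolate 12, and 12 is not quenched but adds 1,2 to prenal to give aldolate 13, which loses LiOH by E1cB (C11–H is benzylic and alpha to C10=O) to give 1-oxatriene 14, which closes thermally to 15; t-BuOH is added before prenal to turn the residual lithium amides into LiOt-Bu, which spares the aldehyde and the silyl ethers and mediates the elimination. The closest known reaction types are the lateral-metalation/anionic cyclisation of ortho-methyl ortho'-carboxamido biaryls and heteroatom-bridged diaryls (to 9-phenanthrols and dibenzazepinones) and the aldol condensation/oxa-6π electrocyclisation (formal 3+3 annulation) of enolisable carbonyl compounds with prenal; what is new is their union, in which the enolate born in the cyclisation is the nucleophile of the annulation. The oxepine ring closes by 7-exo-trig acyl substitution and the pyran ring by disrotatory 6π electrocyclisation of the (Z)-dienone, which is pulled to the closed side by the gem-dimethyl terminus and by the stilbene-type conjugation of the new C10=C11 bond with rings A and B. No stereocentre is formed. The step needs lateral metalation to beat metalation of ring A at the C–H between its two oxygens (future C4–H, the xanthone path) and at the prenyl CH2, which should be secured by the proximity of the methyl group to the complexed base and by the TIPS group that shields that C–H; it needs 1,2-addition to prenal, secured by the β,β-disubstitution; and it needs the (Z)-dienone, which the (E)-isomer should reach by reversible conjugate addition of the liberated diethylamine.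

Step 8
Reactants: 15 bis(triisopropylsilyl) ether of the target
Product: 16 target
Conditions: TBAF (2.2 equiv), AcOH (2.2 equiv), THF, 0 °C → rt
Reagents that add atoms: none
Why: Fluoride cleavage of aryl silyl ethers, buffered with AcOH so that the dienol ether of the pyran and the ortho-prenyl phenol should meet neither strong acid nor free phenoxide base.

**Compound list**

1 | 2-bromo-4-hydroxybenzoic acid | OC(=O)c1ccc(O)cc1Br | starting material
2 | 2-bromo-N,N-diethyl-4-hydroxybenzamide | CCN(CC)C(=O)c1ccc(O)cc1Br | intermediate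
3 | 2-bromo-N,N-diethyl-4-[(triisopropylsilyl)oxy]benzamide | CCN(CC)C(=O)c1ccc(O[Si](C(C)C)(C(C)C)C(C)C)cc1Br | intermediate
4 | 5-bromo-2,4-dihydroxybenzaldehyde | O=Cc1cc(Br)c(O)cc1O | starting material
5 | 5-bromo-2-hydroxy-4-[(triisopropylsilyl)oxy]benzaldehyde | O=Cc1cc(Br)c(O[Si](C(C)C)(C(C)C)C(C)C)cc1O | intermediate
6 | 4-bromo-2-(hydroxymethyl)-5-[(triisopropylsilyl)oxy]phenol (benzylic alcohol, not isolated) | OCc1cc(Br)c(O[Si](C(C)C)(C(C)C)C(C)C)cc1O | intermediate
7 | 4-bromo-2-methyl-5-[(triisopropylsilyl)oxy]phenol | Cc1cc(Br)c(O[Si](C(C)C)(C(C)C)C(C)C)cc1O | intermediate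
8 | lithium 4-lithio-2-methyl-5-[(triisopropylsilyl)oxy]phenolate (dilithio species, not isolated) | [Li]c1cc(C)c(O[Li])cc1O[Si](C(C)C)(C(C)C)C(C)C | intermediate
9 | 2-methyl-4-(3-methylbut-2-en-1-yl)-5-[(triisopropylsilyl)oxy]phenol | Cc1cc(CC=C(C)C)c(O[Si](C(C)C)(C(C)C)C(C)C)cc1O | intermediate
10 | N,N-diethyl-2-{2-methyl-4-(3-methylbut-2-en-1-yl)-5-[(triisopropylsilyl)oxy]phenoxy}-4-[(triisopropylsilyl)oxy]benzamide | CCN(CC)C(=O)c1ccc(O[Si](C(C)C)(C(C)C)C(C)C)cc1Oc1cc(O[Si](C(C)C)(C(C)C)C(C)C)c(CC=C(C)C)cc1C | intermediate
11 | 3-methylbut-2-enal (prenal) | CC(C)=CC=O | starting material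
12 | lithium 2-(3-methylbut-2-en-1-yl)-3,7-bis[(triisopropylsilyl)oxy]dibenz[b,f]oxepin-10-olate (lithium enolate, not isolated) | [Li+].[O-]C1=Cc2cc(CC=C(C)C)c(O[Si](C(C)C)(C(C)C)C(C)C)cc2Oc2cc(O[Si](C(C)C)(C(C)C)C(C)C)ccc12 | intermediate
13 | lithium 3-methyl-1-{2-(3-methylbut-2-en-1-yl)-10-oxo-3,7-bis[(triisopropylsilyl)oxy]-10,11-dihydrodibenz[b,f]oxepin-11-yl}but-2-en-1-olate (lithium aldolate, diastereomer mixture, not isolated) | CC(C)=CC([O-])C1C(=O)c2ccc(O[Si](C(C)C)(C(C)C)C(C)C)cc2Oc2cc(O[Si](C(C)C)(C(C)C)C(C)C)c(CC=C(C)C)cc21.[Li+] | intermediate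
14 | (11Z)-2-(3-methylbut-2-en-1-yl)-11-(3-methylbut-2-en-1-ylidene)-3,7-bis[(triisopropylsilyl)oxy]dibenz[b,f]oxepin-10(11H)-one ((Z)-dienone, not isolated) | O=C1/C(=C\C=C(C)C)c2cc(CC=C(C)C)c(O[Si](C(C)C)(C(C)C)C(C)C)cc2Oc2cc(O[Si](C(C)C)(C(C)C)C(C)C)ccc21 | intermediate
15 | bis(triisopropylsilyl) ether of the target (2,2-dimethyl-2H-pyran fused across C10–C11 of the dibenz[b,f]oxepine with its oxygen on C10; prenyl on C2; OTIPS on C3 and C7) | CC(C)=CCc1cc2c(cc1O[Si](C(C)C)(C(C)C)C(C)C)Oc1cc(O[Si](C(C)C)(C(C)C)C(C)C)ccc1C1=C2C=CC(C)(C)O1 | intermediate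
16 | target | CC(C)=CCc1cc2c(cc1O)Oc1cc(O)ccc1C1=C2C=CC(C)(C)O1 | target

**Step count and risks**

Total steps: 8. Longest linear sequence: 6 steps (steps 3, 4, 5, 6, 7 and 8, from 4).

Steps most likely to fail:

1. Step 7 (carries the label). The interception in one flask may break down: residual lithium amide or alkoxide may consume prenal by self-condensation, the aldolate may revert by retro-aldol cleavage faster than it loses LiOH, or the dienone may stay on the open side. The fallback sets out from 10 and comes back at 15, and uses each stage as a separate, known reaction. 10 is cyclised alone with LiN(i-Pr)2 (THF, 0 °C → rt) and quenched with aqueous NH4Cl to give 2-(3-methylbut-2-en-1-yl)-3,7-bis[(triisopropylsilyl)oxy]dibenz[b,f]oxepin-10(11H)-one F1, which is purified. Its lithium enolate 12, made cleanly with LiN(SiMe3)2 (THF, −78 °C), is treated with 11 and quenched cold to give the β-hydroxy ketone F2. MsCl and Et3N (CH2Cl2, 0 °C) convert F2 into its methanesulfonate F3, which is not isolated; DBU at rt eliminates it to dienone 14, which electrocyclises to 15.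

2. Step 6. C–O bond formation between two ortho-substituted partners may be slow, and silyl transfer from the aryl TIPS ethers to cesium phenoxide may set in at 110 °C. The fallback sets out from 3 and comes back at 10, and replaces the Ullmann coupling by an oxidative coupling at room temperature. Bromine–lithium exchange of 3 (n-BuLi, THF, −78 °C) gives N,N-diethyl-2-lithio-4-[(triisopropylsilyl)oxy]benzamide F4, not isolated, which is borylated with B(Oi-Pr)3 and hydrolysed to {2-(diethylcarbamoyl)-5-[(triisopropylsilyl)oxy]phenyl}boronic acid F5. Chan–Lam coupling of F5 with phenol 9 (Cu(OAc)2, pyridine, 4 Å molecular sieves, CH2Cl2, air, rt) should give 10.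

3. Step 5. The TIPS group may migrate from oxygen to the ortho-lithiated carbon before alkylation, or the alkylation may occur with allylic transposition at the tertiary end of prenyl bromide. The fallback sets out from 7 and comes back at 9, and avoids the aryllithium. Stille allylation of 7 (allyltributylstannane, Pd(P(t-Bu)3)2, toluene, 80 °C) gives 2-methyl-4-(prop-2-en-1-yl)-5-[(triisopropylsilyl)oxy]phenol F6. Cross-metathesis of F6 with 2-methylbut-2-ene (second-generation Grubbs catalyst, CH2Cl2, 40 °C) should give 9.

**Further compounds**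

F1 | step 7 | 2-(3-methylbut-2-en-1-yl)-3,7-bis[(triisopropylsilyl)oxy]dibenz[b,f]oxepin-10(11H)-one | O=C1Cc2cc(CC=C(C)C)c(O[Si](C(C)C)(C(C)C)C(C)C)cc2Oc2cc(O[Si](C(C)C)(C(C)C)C(C)C)ccc21
F2 | step 7 | 11-(1-hydroxy-3-methylbut-2-en-1-yl)-2-(3-methylbut-2-en-1-yl)-3,7-bis[(triisopropylsilyl)oxy]dibenz[b,f]oxepin-10(11H)-one (diastereomer mixture) | CC(C)=CC(O)C1C(=O)c2ccc(O[Si](C(C)C)(C(C)C)C(C)C)cc2Oc2cc(O[Si](C(C)C)(C(C)C)C(C)C)c(CC=C(C)C)cc21
F3 | step 7 | methanesulfonate of F2 (not isolated) | CC(C)=CC(OS(C)(=O)=O)C1C(=O)c2ccc(O[Si](C(C)C)(C(C)C)C(C)C)cc2Oc2cc(O[Si](C(C)C)(C(C)C)C(C)C)c(CC=C(C)C)cc21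
F4 | step 6 | N,N-diethyl-2-lithio-4-[(triisopropylsilyl)oxy]benzamide (not isolated) | CCN(CC)C(=O)c1ccc(O[Si](C(C)C)(C(C)C)C(C)C)cc1[Li]
F5 | step 6 | {2-(diethylcarbamoyl)-5-[(triisopropylsilyl)oxy]phenyl}boronic acid | CCN(CC)C(=O)c1ccc(O[Si](C(C)C)(C(C)C)C(C)C)cc1B(O)O
F6 | step 5 | 2-methyl-4-(prop-2-en-1-yl)-5-[(triisopropylsilyl)oxy]phenol | Cc1cc(CC=C)c(O[Si](C(C)C)(C(C)C)C(C)C)cc1O
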